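**Retrosynthetic overview**

1. Ballotiquinone ⇒ its 11,12,14-tri-O-methyl arene lactone; the hydroxyquinone is unveiled last by oxidative demethylation (water supplies both carbonyl oxygens) and hydrolysis of the C12 methyl ether.
2. The C6–O and C7–O bonds and the 19,6-lactone ⇒ one face-selective osmylation of a C6=C7 alkene in a tricyclic methyl ester, the new 6-hydroxyl then taking over the C19 acyl group; C1–OH by reagent-controlled ketone reduction.
3. Ring B ⇒ ring-closing metathesis (C6=C7) of a divinyl (E)-benzylidene cyclohexanone.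
4. That dienone ⇒ three-component union of a vinyl nucleophile, an (S)-4-carbomethoxy-4-methylcyclohexenone (C5–C6 bond) and a 2-vinylbenzaldehyde (C10=C20 by aldol addition and dehydration).
5. Ring A enone ⇒ new enantioselective Robinson annulation of an α-formyl ester with methyl vinyl ketone; arene from 1,2,4-trimethoxybenzene. Ring order: C (arene, bought) → A → B → lactone.

Assumption: carbons are called C1–C20 by icetexane numbering (C19 = lactone carbonyl, C20 = ring B methine), and methyl 2-methyl-3-oxopropanoate is taken as a commercial starting material.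

**Route**

Step 1
Reactants: 1 1,2,4-trimethoxybenzene
Product: 3 2-(2,3,6-trimethoxyphenyl)propan-2-ol, via aryllithium 2 (not isolated)
Conditions: n-BuLi (1.1 equiv), THF, 0 °C; acetone, −78 °C to rt; H2O
Reagents that add atoms: acetone, CC(C)=O
Why: Directed ortho-lithiation takes place at the ring CH flanked by two methoxy groups and the aryllithium adds 1,2 to acetone, so the future isopropyl carbon enters regiospecifically between O-12 and O-14; no stereocentre is formed.

Step 2
Reactants: 3 2-(2,3,6-trimethoxyphenyl)propan-2-ol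
Product: 4 2-isopropyl-1,3,4-trimethoxybenzene
Conditions: Et3SiH, CF3CO2H, CH2Cl2, 0 °C to rt
Reagents that add atoms: none
Why: Ionic hydrogenation, in which acid ionises the tertiary benzylic alcohol to a cation stabilised by the electron-rich ring and the silane delivers hydride, leaves the aryl ethers untouched.

Step 3
Reactants: 4 2-isopropyl-1,3,4-trimethoxybenzene
Product: 5 1-bromo-3-isopropyl-2,4,5-trimethoxybenzene
Conditions: NBS, MeCN, 0 °C
Reagents that add atoms: N-bromosuccinimide, O=C1CCC(=O)N1Br
Why: Electrophilic aromatic bromination is expected at position 6 of 4 (future C8), the CH that is ortho to one methoxy group and para to another as in 1,2,4-trimethoxybenzene itself, in preference to the CH activated by only one ortho methoxy group.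

Step 4
Reactants: 5 1-bromo-3-isopropyl-2,4,5-trimethoxybenzene
Product: 7 2-bromo-4-isopropyl-3,5,6-trimethoxybenzaldehyde, via α-chloro ether 6 (not isolated)
Conditions: Cl2CHOCH3, TiCl4, CH2Cl2, −20 to 0 °C; H2O
Reagents that add atoms: dichloromethyl methyl ether, COC(Cl)Cl; water, O
Why: Rieche formylation (Friedel–Crafts reaction of the TiCl4-activated dichloromethyl ether) can only occur at the last free ring position (future C9, ortho to a methoxy group), and hydrolysis of the α-chloro ether on work-up releases the aldehyde carbon that becomes C20.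

Step 5
Reactants: 7 2-bromo-4-isopropyl-3,5,6-trimethoxybenzaldehyde
Product: 8 4-isopropyl-3,5,6-trimethoxy-2-vinylbenzaldehyde
Conditions: CH2=CH–B(pin), Pd(PPh3)4 (5 mol%), K2CO3, 1,4-dioxane/H2O, 90 °C
Reagents that add atoms: vinylboronic acid pinacol ester, C=CB1OC(C)(C)C(C)(C)O1
Why: Suzuki–Miyaura coupling at the aryl bromide, whose oxidative addition to zerovalent palladium is helped by the ortho formyl group, installs the vinyl group (future C7) without touching the aldehyde.

Step 6
Reactants: 9 methyl 2-methyl-3-oxopropanoate; 10 methyl vinyl ketone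
Product: 12 methyl (S)-1-methyl-4-oxocyclohex-2-ene-1-carboxylate, via Michael adduct 11 (not isolated)
Conditions: 9-O-(9-phenanthryl)cupreidine or its cupreine pseudo-enantiomer (10 mol%), CH2Cl2, −20 °C; then p-TsOH·H2O (0.2 equiv), PhMe, 80 °C
Reagents that add atoms: none
Why: Proposed new method: catalytic enantioselective Robinson annulation of an acyclic α-formyl ester, in which the quinuclidine nitrogen of the catalyst deprotonates the hydrogen-bonded enol of 9, the catalyst's phenolic OH binds the carbonyl of methyl vinyl ketone, and conjugate addition through this organised ion pair creates the C4 quaternary centre of 11 with (S) configuration (the two pseudo-enantiomeric catalysts give opposite antipodes, so whichever gives (S) is used), after which acid drives the intramolecular aldol condensation of the methyl ketone onto the non-enolisable aldehyde to close ring A without touching C4; the closest known reaction type is the cinchona-alkaloid-catalysed Michael addition of α-substituted β-keto esters to vinyl ketones, together with the racemic Robinson annulation of α-formyl esters.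

Step 7
Reactants: 12 methyl (S)-1-methyl-4-oxocyclohex-2-ene-1-carboxylate; 8 4-isopropyl-3,5,6-trimethoxy-2-vinylbenzaldehyde
Product: 14 methyl (1S,2R)-3-[hydroxy(4-isopropyl-3,5,6-trimethoxy-2-vinylphenyl)methyl]-1-methyl-4-oxo-2-vinylcyclohexane-1-carboxylate (epimer mixture at ring C3 and at the carbinol carbon), via zirconium enolate 13 (not isolated)
Conditions: Cp2ZrCl2, CH2=CHMgBr, THF, 0 °C; then 12, [Rh(cod)(MeCN)2]BF4 (5 mol%), (S)-BINAP (6 mol%), THF, rt; then 8, 0 °C
Reagents that add atoms: vinylmagnesium bromide, C=C[Mg]Br (converted in the flask with Cp2ZrCl2 into chloro(vinyl)zirconocene, [Zr+4].[Cl-].[CH-]=C.c1cc[cH-]c1.c1cc[cH-]c1)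
Why: Rhodium-catalysed asymmetric 1,4-addition of an alkenylzirconocene with aldol trapping of the zirconium enolate (three-component coupling), in which (S)-BINAP, the ligand that gives (S)-3-substituted cyclohexanones from cyclohex-2-enone, delivers vinyl under catalyst control to the C5 face cis to the ester, and the regiodefined C10 enolate then adds to aldehyde 8 (the C10 and C20 centres are erased in step 8).

Step 8
Reactants: 14 methyl (1S,2R)-3-[hydroxy(4-isopropyl-3,5,6-trimethoxy-2-vinylphenyl)methyl]-1-methyl-4-oxo-2-vinylcyclohexane-1-carboxylate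
Product: 16 methyl (1S,2R,3E)-3-[(4-isopropyl-3,5,6-trimethoxy-2-vinylphenyl)methylidene]-1-methyl-4-oxo-2-vinylcyclohexane-1-carboxylate, via mesylate 15 (not isolated)
Conditions: MsCl, Et3N, CH2Cl2, 0 °C; then DBU, rt
Reagents that add atoms: none
Why: Mesylation of the aldol followed by DBU-mediated E1cB elimination gives the conjugated (E)-benzylidene ketone, in which the aryl group lies anti to the carbonyl and therefore cis to C5, the geometry needed for ring closure.

Step 9
Reactants: 16 methyl (1S,2R,3E)-3-[(4-isopropyl-3,5,6-trimethoxy-2-vinylphenyl)methylidene]-1-methyl-4-oxo-2-vinylcyclohexane-1-carboxylate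
Product: 17 methyl (4S,5R)-11,12,14-trimethoxy-1-oxoicetexa-6,8,10(20),11,13-pentaen-19-oate
Conditions: second-generation Hoveyda–Grubbs catalyst, RuCl2(H2IMes)(=CH–C6H4-2-O-i-Pr) (5 mol%), PhMe (5 mM), 80 °C
Reagents that add atoms: none
Why: Ring-closing metathesis of the two terminal vinyl groups, held close by the (E)-benzylidene unit and the ortho-disubstituted arene, closes the seven-membered ring B with a necessarily cis C6=C7 bond and loss of ethene, while the electron-poor trisubstituted enone alkene does not take part.

Step 10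
Reactants: 17 methyl (4S,5R)-11,12,14-trimethoxy-1-oxoicetexa-6,8,10(20),11,13-pentaen-19-oate
Product: 19 (4S,5R,6R,7S)-7-hydroxy-11,12,14-trimethoxy-1-oxoicetexa-8,10(20),11,13-tetraen-19,6-olide, via 6,7-diol ester 18 (not isolated)
Conditions: OsO4 (5 mol%), NMO, acetone/H2O, 0 °C to rt; then DBU (0.3 equiv), PhMe, 50 °C
Reagents that add atoms: N-methylmorpholine N-oxide, C[N+]1([O-])CCOCC1; water, O
Why: Upjohn dihydroxylation followed by lactonisation, in which OsO4 adds suprafacially to the electron-rich C6=C7 styrene bond (the C10=C20 enone bond is deactivated) on the ring B face that carries H5, away from the C4 quaternary carbon and the C5–C10 ring bond, which sets 6R and 7S as a cis-diol, and DBU-catalysed acyl transfer from the neighbouring methyl ester to the 6-hydroxyl then closes the five-membered trans-fused lactone in preference to the bridged six-membered alternative through O7.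

Step 11
Reactants: 19 (4S,5R,6R,7S)-7-hydroxy-11,12,14-trimethoxy-1-oxoicetexa-8,10(20),11,13-tetraen-19,6-olide
Product: 20 (1R,4S,5R,6R,7S)-1,7-dihydroxy-11,12,14-trimethoxyicetexa-8,10(20),11,13-tetraen-19,6-olide
Conditions: (S)-2-methyl-CBS-oxazaborolidine (0.5 equiv), catecholborane (3 equiv), PhMe, −78 to −40 °C
Reagents that add atoms: none
Why: Corey–Bakshi–Shibata reduction, in which the (S)-oxazaborolidine treats the alkenyl arm (C10) as the large group and delivers hydride to the ketone face that gives the 1R alcohol under reagent control, reduces the enone 1,2 and leaves the lactone intact at low temperature.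

Step 12
Reactants: 20 (1R,4S,5R,6R,7S)-1,7-dihydroxy-11,12,14-trimethoxyicetexa-8,10(20),11,13-tetraen-19,6-olide
Product: 21 (1R,4S,5R,6R,7S)-1,7-dihydroxy-12-methoxy-11,14-dioxoicetexa-8,10(20),12-trien-19,6-olide
Conditions: (NH4)2Ce(NO3)6 (2.5 equiv), MeCN/H2O, 0 °C
Reagents that add atoms: water, O
Why: Oxidative demethylation of the para-dimethoxy pair (two one-electron oxidations of the arene with water adding at C11 and C14 and loss of two methanol) gives the 12-methoxy-para-quinone faster than the secondary alcohols are oxidised, and no stereocentre is touched.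

Step 13
Reactants: 21 (1R,4S,5R,6R,7S)-1,7-dihydroxy-12-methoxy-11,14-dioxoicetexa-8,10(20),12-trien-19,6-olide
Product: 22 ballotiquinone [(1R,4S,5R,6R,7S)-1,7,12-trihydroxy-11,14-dioxoicetexa-8,10(20),12-trien-19,6-olide]
Conditions: aq. NaOH (0.5 M), THF, 0 °C; then 1 M HCl
Reagents that add atoms: sodium hydroxide, [Na+].[OH-]
Why: Hydroxide adds to C12 of the vinylogous ester and expels methoxide (addition–elimination) to give the stable hydroxyquinone anion, and acidification reprotonates it and re-closes any lactone opened by the base without touching a stereocentre.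

**Compound list**

1 | 1,2,4-trimethoxybenzene | COc1ccc(OC)c(OC)c1 | starting material
2 | (2,3,6-trimethoxyphenyl)lithium | [Li]c1c(OC)ccc(OC)c1OC | intermediate (not isolated)
3 | 2-(2,3,6-trimethoxyphenyl)propan-2-ol | COc1ccc(OC)c(C(C)(C)O)c1OC | intermediate
4 | 2-isopropyl-1,3,4-trimethoxybenzene | COc1ccc(OC)c(C(C)C)c1OC | intermediate
5 | 1-bromo-3-isopropyl-2,4,5-trimethoxybenzene | COc1cc(Br)c(OC)c(C(C)C)c1OC | intermediate
6 | 2-bromo-1-[chloro(methoxy)methyl]-4-isopropyl-3,5,6-trimethoxybenzene (α-chloro ether) | COC(Cl)c1c(OC)c(OC)c(C(C)C)c(OC)c1Br | intermediate (not isolated)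
7 | 2-bromo-4-isopropyl-3,5,6-trimethoxybenzaldehyde | O=Cc1c(OC)c(OC)c(C(C)C)c(OC)c1Br | intermediate
8 | 4-isopropyl-3,5,6-trimethoxy-2-vinylbenzaldehyde | O=Cc1c(OC)c(OC)c(C(C)C)c(OC)c1C=C | intermediate
9 | methyl 2-methyl-3-oxopropanoate | COC(=O)C(C)C=O | starting material
10 | methyl vinyl ketone (but-3-en-2-one) | CC(=O)C=C | starting material
11 | methyl (S)-2-formyl-2-methyl-5-oxohexanoate (Michael adduct) | COC(=O)[C@@](C=O)(C)CCC(C)=O | intermediate (not isolated)
12 | methyl (S)-1-methyl-4-oxocyclohex-2-ene-1-carboxylate | COC(=O)[C@@]1(C)CCC(=O)C=C1 | intermediate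
13 | chlorozirconocene enolate (enolate bond C3=C4) of methyl (1S,2S)-1-methyl-4-oxo-2-vinylcyclohexane-1-carboxylate, vinyl cis to the ester | C=C[C@@H]1C=C([O-])CC[C@]1(C)C(=O)OC.[Zr+4].[Cl-].c1cc[cH-]c1.c1cc[cH-]c1 | intermediate (not isolated)
14 | methyl (1S,2R)-3-[hydroxy(4-isopropyl-3,5,6-trimethoxy-2-vinylphenyl)methyl]-1-methyl-4-oxo-2-vinylcyclohexane-1-carboxylate, epimer mixture at ring C3 and the carbinol carbon | C=C[C@@H]1C(C(O)c2c(C=C)c(OC)c(C(C)C)c(OC)c2OC)C(=O)CC[C@]1(C)C(=O)OC | intermediate
15 | methanesulfonate of 14 | C=C[C@@H]1C(C(OS(C)(=O)=O)c2c(C=C)c(OC)c(C(C)C)c(OC)c2OC)C(=O)CC[C@]1(C)C(=O)OC | intermediate (not isolated)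
16 | methyl (1S,2R,3E)-3-[(4-isopropyl-3,5,6-trimethoxy-2-vinylphenyl)methylidene]-1-methyl-4-oxo-2-vinylcyclohexane-1-carboxylate | C=C[C@@H]1/C(=C\c2c(C=C)c(OC)c(C(C)C)c(OC)c2OC)C(=O)CC[C@]1(C)C(=O)OC | intermediate
17 | methyl (4S,5R)-11,12,14-trimethoxy-1-oxoicetexa-6,8,10(20),11,13-pentaen-19-oate (ring A cyclohexanone fused at C5–C10 to the benzo-fused cycloheptadiene ring B) | CC(C)c1c(OC)c(OC)c2c(c1OC)C=C[C@@H]1C(=C2)C(=O)CC[C@]1(C)C(=O)OC | intermediate
18 | methyl (4S,5R,6R,7S)-6,7-dihydroxy-11,12,14-trimethoxy-1-oxoicetexa-8,10(20),11,13-tetraen-19-oate | CC(C)c1c(OC)c(OC)c2c(c1OC)[C@H](O)[C@H](O)[C@@H]1C(=C2)C(=O)CC[C@]1(C)C(=O)OC | intermediate (not isolated)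
19 | (4S,5R,6R,7S)-7-hydroxy-11,12,14-trimethoxy-1-oxoicetexa-8,10(20),11,13-tetraen-19,6-olide | CC(C)c1c(OC)c(OC)c2c(c1OC)[C@H](O)[C@@H]1OC(=O)[C@@]3(C)CCC(=O)C(=C2)[C@@H]13 | intermediate
20 | (1R,4S,5R,6R,7S)-1,7-dihydroxy-11,12,14-trimethoxyicetexa-8,10(20),11,13-tetraen-19,6-olide | CC(C)c1c(OC)c(OC)c2c(c1OC)[C@H](O)[C@@H]1OC(=O)[C@@]3(C)CC[C@@H](O)C(=C2)[C@@H]13 | intermediate
21 | (1R,4S,5R,6R,7S)-1,7-dihydroxy-12-methoxy-11,14-dioxoicetexa-8,10(20),12-trien-19,6-olide | CC(C)C1=C(OC)C(=O)C2=C(C1=O)[C@H](O)[C@@H]1OC(=O)[C@@]3(C)CC[C@@H](O)C(=C2)[C@@H]13 | intermediate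
22 | ballotiquinone, (1R,4S,5R,6R,7S)-1,7,12-trihydroxy-11,14-dioxoicetexa-8,10(20),12-trien-19,6-olide | CC(C)C1=C(O)C(=O)C2=C(C1=O)[C@H](O)[C@@H]1OC(=O)[C@@]3(C)CC[C@@H](O)C(=C2)[C@@H]13 | target

**Step count and risks**

Total steps: 13. Longest linear sequence: 12 (steps 1–5, then 7–13); the ring A branch is step 6 and joins at step 7.

Steps most likely to fail:

Step 6 (the new annulation). The α-formyl ester enol is small and methyl vinyl ketone reacts quickly even without catalyst, so the enantioselectivity may be low. Fallback, known chemistry: setting out from 9 and 10, run the classical racemic Robinson annulation (Et3N, then p-TsOH) and resolve the racemic enone by preparative chiral SFC. The unwanted methyl (R)-1-methyl-4-oxocyclohex-2-ene-1-carboxylate F1 is discarded and the (S)-enantiomer comes back to the route as 12.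

Step 7. The rhodium–BINAP catalyst may be too slow at the neopentyl C5 position, or the hindered aldehyde 8 may not trap the zirconium enolate. Fallback: setting out from 12, copper-mediated conjugate addition of vinylmagnesium bromide in the presence of Me3SiCl (CuBr·SMe2, THF, −78 °C) gives methyl (1S,2R)-1-methyl-4-[(trimethylsilyl)oxy]-2-vinylcyclohex-3-ene-1-carboxylate F2, which is isolated. A BF3·OEt2-promoted Mukaiyama aldol reaction with 8 then comes back to the route at 14. C5 selectivity is then substrate-controlled, and any C5 epimer is removed by chromatography after step 8.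

Step 10. Osmium may attack the other face of C6=C7, which would end in the cis-fused lactone. Fallback: setting out from 17, a Woodward cis-hydroxylation (I2, AgOAc, AcOH, then water) puts iodine on the face osmium prefers; acetate opens the iodonium ion from the other side and the acetoxonium ion is hydrolysed. Both oxygens therefore end up on the opposite face, giving methyl (4S,5R,6R,7S)-7-acetoxy-6-hydroxy-11,12,14-trimethoxy-1-oxoicetexa-8,10(20),11,13-tetraen-19-oate F3. K2CO3 in MeOH removes the acetate and comes back to the route at 18, which lactonises to 19 as in step 10.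

Further compounds
F1 | step 6 | methyl (R)-1-methyl-4-oxocyclohex-2-ene-1-carboxylate | COC(=O)[C@]1(C)CCC(=O)C=C1
F2 | step 7 | methyl (1S,2R)-1-methyl-4-[(trimethylsilyl)oxy]-2-vinylcyclohex-3-ene-1-carboxylate | C=C[C@@H]1C=C(O[Si](C)(C)C)CC[C@]1(C)C(=O)OC
F3 | step 10 | methyl (4S,5R,6R,7S)-7-acetoxy-6-hydroxy-11,12,14-trimethoxy-1-oxoicetexa-8,10(20),11,13-tetraen-19-oate | CC(C)c1c(OC)c(OC)c2c(c1OC)[C@H](OC(C)=O)[C@H](O)[C@@H]1C(=C2)C(=O)CC[C@]1(C)C(=O)OC
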